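**Strategy.** The route rests on disconnecting the bond between C2 of ring C and C1′ of the B ring. The flat chromone 7 (5-hydroxy-7-methoxy-8-prenylchromen-4-one) serves as the dehydro form of the chromanone. Its C2 is the β-carbon of the vinylogous ester O1–C2=C3–C4=O, so a rhodium-catalysed enantioselective 1,4-addition of (3-hydroxy-4-methoxyphenyl)boronic acid joins both halves, returns ring C to the chromanone level and sets the only stereocentre, C2 (S), in the last step without protecting groups. Chromone 7 is reached in three steps; its C8 prenyl group is delivered from O5 by a europium-catalysed para-Claisen–Cope cascade.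

Key step: step 4

Remark: the (S)-ligand is chosen on the assumption that chromone 7 presents C2=C3 to rhodium with the same enantioface preference as 2-cyclohexenone. (S)-Biaryl bisphosphines give (S)-3-arylcyclohexanones, which maps onto Re-face attack at C2 and the 2S product. Should the sense prove opposite, the (R)-ligand would be used with no other change. "Prenyl" means 3-methylbut-2-en-1-yl throughout.

**Step 1**
Reactants: 1 1-(2,6-dihydroxy-4-methoxyphenyl)ethan-1-one
Product: 2 1-{2-hydroxy-4-methoxy-6-[(3-methylbut-2-en-1-yl)oxy]phenyl}ethan-1-one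
Conditions: prenyl bromide (1.05 equiv), K2CO3 (1.2 equiv), acetone, reflux
Reagents that add atoms: prenyl bromide (1-bromo-3-methylbut-2-ene), CC(C)=CCBr
Why: Williamson ether synthesis; the two phenols of 1 are equivalent, and after the first O-alkylation the remaining hydroxyl is locked in a hydrogen bond to the acetyl carbonyl, so mono-O-prenylation should dominate over bis-alkylation and C-alkylation under K2CO3/acetone.

**Step 2**
Reactants: 2 1-{2-hydroxy-4-methoxy-6-[(3-methylbut-2-en-1-yl)oxy]phenyl}ethan-1-one
Product: 4 7-methoxy-5-[(3-methylbut-2-en-1-yl)oxy]-4H-chromen-4-one, via enaminone 3 (not isolated)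
Conditions: DMF-DMA (2 equiv), toluene, 95 °C; concentrate; then AcOH, 60 °C
Reagents that add atoms: N,N-dimethylformamide dimethyl acetal, COC(OC)N(C)C
Why: Enaminone route to chromones; condensation of the methyl ketone with DMF-DMA gives the β-dimethylaminoenone 3, whose free phenol closes ring C by oxa-Michael addition with loss of dimethylamine, and the weak acid is chosen to spare the acid-labile prenyl ether.

**Step 3**
Reactants: 4 7-methoxy-5-[(3-methylbut-2-en-1-yl)oxy]-4H-chromen-4-one
Product: 7 5-hydroxy-7-methoxy-8-(3-methylbut-2-en-1-yl)-4H-chromen-4-one, via ortho-dienone 5 (not isolated), via para-dienone 6 (not isolated)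
Conditions: Eu(fod)3 (10 mol %), NaHCO3, PhCl, 85 °C
Reagents that add atoms: none
Why: Aromatic para-Claisen–Cope cascade; Eu(III) chelated between C4=O and O5 promotes the [3,3] shift of the prenyl ether to C6 (dienone 5, 1,1-dimethylallyl group), a Cope [3,3] shift then moves the group to C8, the only position para to O5, restoring the linear prenyl chain (dienone 6), and tautomerisation gives the chelated phenol 7.

**Step 4**
Reactants: 7 5-hydroxy-7-methoxy-8-(3-methylbut-2-en-1-yl)-4H-chromen-4-one; 8 (3-hydroxy-4-methoxyphenyl)boronic acid (2.5 equiv)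
Product: 9 (2S)-5-hydroxy-2-(3-hydroxy-4-methoxyphenyl)-7-methoxy-8-(3-methylbut-2-en-1-yl)-2,3-dihydro-4H-chromen-4-one
Conditions: [Rh(OH)(cod)]2 (2.5 mol %), (S)-MeO-F12-BIPHEP [(S)-2,2′-bis[bis(3,4,5-trifluorophenyl)phosphino]-6,6′-dimethoxy-1,1′-biphenyl] (5.5 mol %, pre-mixed), dioxane/H2O 10:1, 35 °C, no added base
Reagents that add atoms: none
Why: Hayashi–Miyaura rhodium-catalysed asymmetric 1,4-addition: transmetalation of 8 to the hydroxo-rhodium(I) bisphosphine complex gives an aryl–rhodium species that binds and inserts the C2=C3 bond of 7, forming the C2–C1′ bond and an oxa-π-allyl rhodium enolate over C3–C4–O, which water protonates to release 9 and the Rh–OH catalyst. The closest known reaction type is this same addition of arylboronic acids to chromones to give flavanones, and no ring is closed because ring C is already in place and only drops from the 4-pyranone to the dihydropyranone level. The new stereocentre C2 is set by the catalyst alone: the (S)-biaryl bisphosphine is expected to shield the Si face of C2 so that the aryl group is delivered to the Re face, which corresponds to 2S. The step needs 1,4- over 1,2-addition, an inert prenyl alkene, a single addition and no erosion of configuration; the unactivated trisubstituted alkene does not insert into aryl–Rh(I), the product ketone is deactivated by the A ring and by the hydrogen bond from 5-OH, and the base-free, near-neutral medium avoids the retro-oxa-Michael ring opening that racemises flavanones. The hydrogen bond from 5-OH to C4=O should keep C2 electrophilic despite the electron-rich A ring, and the excess of 8 covers protodeboronation.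

**Compound list**
1 | 1-(2,6-dihydroxy-4-methoxyphenyl)ethan-1-one | CC(=O)c1c(O)cc(OC)cc1O | starting material
2 | 1-{2-hydroxy-4-methoxy-6-[(3-methylbut-2-en-1-yl)oxy]phenyl}ethan-1-one | CC(=O)c1c(O)cc(OC)cc1OCC=C(C)C | intermediate
3 | (E)-3-(dimethylamino)-1-{2-hydroxy-4-methoxy-6-[(3-methylbut-2-en-1-yl)oxy]phenyl}prop-2-en-1-one (enaminone, not isolated) | CN(C)/C=C/C(=O)c1c(O)cc(OC)cc1OCC=C(C)C | intermediate
4 | 7-methoxy-5-[(3-methylbut-2-en-1-yl)oxy]-4H-chromen-4-one | COc1cc(OCC=C(C)C)c2c(c1)occc2=O | intermediate
5 | 7-methoxy-6-(2-methylbut-3-en-2-yl)-4H-chromene-4,5(6H)-dione (ortho-dienone, C6 racemic, not isolated) | O=C1C(C(C)(C)C=C)C(OC)=CC2=C1C(=O)C=CO2 | intermediate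
6 | 7-methoxy-8-(3-methylbut-2-en-1-yl)-4H-chromene-4,5(8H)-dione (para-dienone, C8 racemic, not isolated) | O=C1C=C(OC)C(CC=C(C)C)C2=C1C(=O)C=CO2 | intermediate
7 | 5-hydroxy-7-methoxy-8-(3-methylbut-2-en-1-yl)-4H-chromen-4-one | O=c1ccoc2c(CC=C(C)C)c(OC)cc(O)c12 | intermediate
8 | (3-hydroxy-4-methoxyphenyl)boronic acid | COc1ccc(B(O)O)cc1O | starting material
9 | (2S)-5-hydroxy-2-(3-hydroxy-4-methoxyphenyl)-7-methoxy-8-(3-methylbut-2-en-1-yl)-2,3-dihydro-4H-chromen-4-one | COc1ccc([C@@H]2CC(=O)c3c(O)cc(OC)c(CC=C(C)C)c3O2)cc1O | target

**Step count.** Total steps: 4. Longest linear sequence: 4 (1 → 2 → 4 → 7 → 9; boronic acid 8 is used as purchased).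

**Steps most likely to fail**

1. Step 4. The 5-hydroxy-4-keto unit of 7 may bind rhodium as a β-ketophenolate chelate and slow transmetalation. Insertion into the electron-rich chromone may then lose out to protodeboronation of 8, and a long reaction time may let reversible ring opening erode the configuration at C2. The fallback masks the chelating phenol. It sets out from 7 and comes back at 9. Compound 7 would be treated with MOMCl and i-Pr2NEt (CH2Cl2, 0 °C to rt) to give 7-methoxy-5-(methoxymethoxy)-8-(3-methylbut-2-en-1-yl)-4H-chromen-4-one F1, an acceptor with no acidic chelating site. Addition of 8 under the same rhodium catalysis should then give (2S)-2-(3-hydroxy-4-methoxyphenyl)-7-methoxy-5-(methoxymethoxy)-8-(3-methylbut-2-en-1-yl)-2,3-dihydro-4H-chromen-4-one F2. Acidic methanolysis (HCl, MeOH, 40 °C) removes the acetal without base and should leave C2 and the prenyl group untouched, giving 9.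

2. Step 3. The ortho-dienone may tautomerise before the Cope shift, which would leave the 1,1-dimethylallyl group at C6, or the Lewis acid may simply strip the prenyl group from O5. The fallback builds the C8–prenyl bond by cross-coupling at a position fixed by halogenation. It sets out from 1 and comes back at 7. Mono-protection of 1 (MOMCl, i-Pr2NEt) would give 1-[2-hydroxy-4-methoxy-6-(methoxymethoxy)phenyl]ethan-1-one F3. Iodination ortho to the free phenol (N-iodosuccinimide, DMF, 0 °C) would give 1-[2-hydroxy-3-iodo-4-methoxy-6-(methoxymethoxy)phenyl]ethan-1-one F4. DMF-DMA would convert this into (E)-3-(dimethylamino)-1-[2-hydroxy-3-iodo-4-methoxy-6-(methoxymethoxy)phenyl]prop-2-en-1-one F5, which on warming in AcOH should close to 8-iodo-7-methoxy-5-(methoxymethoxy)-4H-chromen-4-one F6. Stille coupling with tributyl(3-methylbut-2-en-1-yl)stannane (Pd(PPh3)4, DMF, 90 °C) should give 7-methoxy-5-(methoxymethoxy)-8-(3-methylbut-2-en-1-yl)-4H-chromen-4-one F1, and HCl in MeOH would then release 7.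

3. Step 2. The prenyl ether may be cleaved during the acid-promoted ring closure, or DMF-DMA may O-methylate the chelated phenol. The fallback closes ring C before the prenyl group is present. It sets out from 1 and comes back at 4. Compound 1 would be condensed with DMF-DMA to (E)-1-(2,6-dihydroxy-4-methoxyphenyl)-3-(dimethylamino)prop-2-en-1-one F7. This would be cyclised with conc. HCl in CH2Cl2 to 5-hydroxy-7-methoxy-4H-chromen-4-one F8; either equivalent hydroxyl may close, and no acid-labile group is present yet. Mitsunobu etherification of the chelated 5-OH with 3-methylbut-2-en-1-ol (PPh3, DIAD, THF, 0 °C to rt) should then give 4.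

**Further compounds**
F1 | step 4 | 7-methoxy-5-(methoxymethoxy)-8-(3-methylbut-2-en-1-yl)-4H-chromen-4-one | O=c1ccoc2c(CC=C(C)C)c(OC)cc(OCOC)c12
F2 | step 4 | (2S)-2-(3-hydroxy-4-methoxyphenyl)-7-methoxy-5-(methoxymethoxy)-8-(3-methylbut-2-en-1-yl)-2,3-dihydro-4H-chromen-4-one | COc1ccc([C@@H]2CC(=O)c3c(OCOC)cc(OC)c(CC=C(C)C)c3O2)cc1O
F3 | step 3 | 1-[2-hydroxy-4-methoxy-6-(methoxymethoxy)phenyl]ethan-1-one | CC(=O)c1c(O)cc(OC)cc1OCOC
F4 | step 3 | 1-[2-hydroxy-3-iodo-4-methoxy-6-(methoxymethoxy)phenyl]ethan-1-one | CC(=O)c1c(O)c(I)c(OC)cc1OCOC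
F5 | step 3 | (E)-3-(dimethylamino)-1-[2-hydroxy-3-iodo-4-methoxy-6-(methoxymethoxy)phenyl]prop-2-en-1-one | CN(C)/C=C/C(=O)c1c(O)c(I)c(OC)cc1OCOC
F6 | step 3 | 8-iodo-7-methoxy-5-(methoxymethoxy)-4H-chromen-4-one | O=c1ccoc2c(I)c(OC)cc(OCOC)c12
F7 | step 2 | (E)-1-(2,6-dihydroxy-4-methoxyphenyl)-3-(dimethylamino)prop-2-en-1-one | CN(C)/C=C/C(=O)c1c(O)cc(OC)cc1O
F8 | step 2 | 5-hydroxy-7-methoxy-4H-chromen-4-one | O=c1ccoc2cc(OC)cc(O)c12
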